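**Retrosynthetic overview**
1. The ring is numbered C1 (CHOAc), C2=C3(CH3), C4 (CHO-aroyl), C5, C6=C7(CH3), C8–C10, C11 (C(CH3)2). Both esters go on last, and the C1 carbinol comes from Corey–Bakshi–Shibata reduction of the (2Z,6E)-cycloundecadienone 11.
2. The key disconnection excises C11. The motif O=C1–C11(CH3)2–C10H2 is a ring ketone flanked by a quaternary ring carbon and then a ring CH2. This is the retron of a 1-oxy-11,11-dimethylbicyclo[8.1.0]undecane. Breaking its zero bridge C1–C10 pushes the apex C11 into the ring, so the ten-membered ring becomes the eleven-membered ring.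
3. The cyclopropanol comes from C(CH3)2 transfer to the C1=C10 silyl enol ether 8 of a ten-membered ring. An anionic oxy-Cope rearrangement of cyclohexenol 5 delivers 8 regiospecifically. C1=O, three CH2 groups and E-C6=C7 form the oxy-Cope retron, and Z-C2=C3 is the old cyclohexene alkene.
4. Compound 5 comes from (R)-carvone. Luche reduction fixes C4, allylic oxidation makes C1=O, and vinyl addition completes the 1,5-diene.
5. Ring order: six-membered (purchased), ten-membered (step 5), three-membered fused on ten-membered (step 6, transient), eleven-membered (step 6).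

Key step: step 6

Assumption: 2,2-diiodopropane and 4-(tert-butyldimethylsilyloxy)benzoic acid are taken as purchasable. The cyclopropane stereocentres of 9 and 10 are drawn for one face of attack because both faces lead to the same product.

Step 1
Reactants: 1 (R)-(−)-carvone
Product: 2 (−)-cis-carveol [(1R,5R)-2-methyl-5-(prop-1-en-2-yl)cyclohex-2-en-1-ol]
Conditions: NaBH4, CeCl3·7H2O, MeOH, −78 to 0 °C
Reagents that add atoms: none
Why: Luche reduction adds hydride 1,2 only and axially on the half-chair with the isopropenyl group equatorial, which should give the equatorial cis (1R) carbinol that becomes C4 of the target.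

Step 2
Reactants: 2 (−)-cis-carveol
Product: 3 cis-carveol TBS ether [tert-butyldimethyl{[(1R,5R)-2-methyl-5-(prop-1-en-2-yl)cyclohex-2-en-1-yl]oxy}silane]
Conditions: t-BuMe2SiCl, imidazole, DMF, rt
Reagents that add atoms: tert-butyldimethylsilyl chloride, CC(C)(C)[Si](C)(C)Cl
Why: Standard silyl ether formation touches no stereocentre, and the TBS group should withstand the chromium oxidant, Grignard reagent, KH, zinc carbenoid, methoxide and borane that follow.

Step 3
Reactants: 3 cis-carveol TBS ether
Product: 4 (4R,6R)-4-(tert-butyldimethylsilyloxy)-3-methyl-6-(prop-1-en-2-yl)cyclohex-2-en-1-one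
Conditions: CrO3, 3,5-dimethylpyrazole, CH2Cl2, −20 °C
Reagents that add atoms: chromium trioxide, O=[Cr](=O)=O
Why: Allylic C–H oxidation with the CrO3–3,5-dimethylpyrazole complex should attack the ring CH2 at the CH terminus of the trisubstituted alkene, as in the oxidation of isopropenyl-bearing cyclohexene terpenes to enones, and leave the 1,1-disubstituted alkene and both stereocentres alone.

Step 4
Reactants: 4 silyloxy enone
Product: 5 (1R,4R,6R)-4-(tert-butyldimethylsilyloxy)-1-ethenyl-3-methyl-6-(prop-1-en-2-yl)cyclohex-2-en-1-ol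
Conditions: CH2=CHMgBr, LaCl3·2LiCl (0.3 equiv), THF, −78 to 0 °C
Reagents that add atoms: vinylmagnesium bromide, C=C[Mg]Br
Why: In this LaCl3-promoted 1,2-Grignard addition, which suppresses enolisation at C6, the nucleophile should approach the face opposite the isopropenyl and silyloxy groups, setting C1 as R with the two alkenyl groups trans as the chair oxy-Cope needs.

Step 5
Reactants: 5 divinylcyclohexenol
Product: 8 (1(10)Z,2Z,4R,6E)-4-(tert-butyldimethylsilyloxy)-3,7-dimethyl-1-(trimethylsilyloxy)cyclodeca-1(10),2,6-triene, via potassium alkoxide 6 (not isolated), via potassium cyclodecatrienolate 7 (not isolated)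
Conditions: KH, 18-crown-6, THF, 0 °C to rt; then Me3SiCl, Et3N, −78 °C
Reagents that add atoms: chlorotrimethylsilane, C[Si](C)(C)Cl
Why: The anionic oxy-Cope rearrangement ([3,3], six- to ten-membered) should run through a chair with both ring bonds pseudo-equatorial, which makes C6=C7 E and C1=C10 ring-trans, keeps the old cyclohexene alkene as Z-C2=C3, and releases the enolate at C1/C10 only for O-silylation; closely related isopropenyl-substituted vinylcyclohexenols are known to do this.

Step 6
Reactants: 8 ten-membered silyl dienol ether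
Product: 11 (2Z,4R,6E)-4-(tert-butyldimethylsilyloxy)-3,7,11,11-tetramethylcycloundeca-2,6-dien-1-one, via siloxycyclopropane 9 (not isolated), via sodium cyclopropanolate 10 (not isolated)
Conditions: Et2Zn, (CH3)2CI2, CH2Cl2, −10 °C to rt; pyridine quench, filtration, solvent swap; NaOMe (0.2 equiv), MeOH–THF, 0 °C to rt
Reagents that add atoms: 2,2-diiodopropane, CC(C)(I)I
Why: Proposed new method: the electrophilic zinc carbenoid Zn(C(CH3)2I)2 should transfer C(CH3)2 in a concerted, stereospecific [2+1] addition to the most electron-rich alkene of 8, the C1=C10 silyl enol ether, closing the three-membered ring of 9; methoxide then removes Me3Si, and cyclopropanolate 10 collapses to the C1 ketone while the zero bridge C1–C10 breaks and C10 is protonated by methanol (homoketonization, SE2), so C11 ends up inside the ring. The closest known reaction types are the Furukawa–Simmons–Smith cyclopropanation of silyl enol ethers, isopropylidene transfer from Et2Zn/2,2-diiodopropane to alkenes, and the base-induced opening of 2,2-dialkylcyclopropanols at the bond to the less substituted carbon (1,2,2-trimethylcyclopropanol gives pinacolone); what is new is their union as a one-carbon C(CH3)2 insertion that enlarges a medium ring. The eleven-membered ring is not closed by bond formation but arises from the ten-membered ring by strain-releasing scission of the bond it shares with the cyclopropane. No new stereocentre survives, because C1 becomes sp2, C10 becomes CH2 and C11 carries two methyl groups, so both faces of attack and any enol ether isomer converge on one product while C4 and the 2Z and 6E alkenes are spectators. Two selectivities are needed: attack at the enol ether rather than the two trisubstituted alkenes, secured by its much higher nucleophilicity, and cleavage of C1–C10 rather than C1–C11, secured by the gem-dimethyl apex because the alternative would put the developing carbanion on a tertiary carbon. Catalytic methoxide at or below room temperature should spare the Z-enone geometry, the C4–H and the TBS ether.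

Step 7
Reactants: 11 cycloundecadienone
Product: 12 (1R,2Z,4R,6E)-4-(tert-butyldimethylsilyloxy)-3,7,11,11-tetramethylcycloundeca-2,6-dien-1-ol
Conditions: (S)-Me-CBS [(S)-1-methyl-3,3-diphenyltetrahydro-1H,3H-pyrrolo[1,2-c][1,3,2]oxazaborole] (0.3 equiv), catecholborane, toluene, −78 to −40 °C
Reagents that add atoms: none
Why: In the Corey–Bakshi–Shibata reduction the ketone should bind with the tert-alkyl C11 side as the large group, so the (S)-catalyst delivers hydride to the face that gives the 1R carbinol (cis to the C4 oxygen), while catecholborane at low temperature avoids hydroboration of the alkenes.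

Step 8
Reactants: 12 allylic alcohol
Product: 13 (1R,2Z,4R,6E)-4-(tert-butyldimethylsilyloxy)-3,7,11,11-tetramethylcycloundeca-2,6-dien-1-yl acetate
Conditions: Ac2O, Et3N, 4-(dimethylamino)pyridine (0.2 equiv), CH2Cl2, rt
Reagents that add atoms: acetic anhydride, CC(=O)OC(C)=O
Why: Nucleophile-catalysed acylation should acetylate even the neopentylic carbinol and leaves the C1–O bond, and thus the configuration, untouched.

Step 9
Reactants: 13 silyl ether acetate
Product: 14 (1R,2Z,4R,6E)-4-hydroxy-3,7,11,11-tetramethylcycloundeca-2,6-dien-1-yl acetate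
Conditions: HF·pyridine, pyridine, THF, 0 °C to rt
Reagents that add atoms: none
Why: Fluoride desilylation in a buffered, weakly acidic medium generates no alkoxide, so the C1 acetate should not migrate across the Z alkene to the C4 oxygen.

Step 10
Reactants: 14 hydroxy acetate; 15 4-(tert-butyldimethylsilyloxy)benzoic acid
Product: 16 (1R,2Z,4R,6E)-1-acetoxy-3,7,11,11-tetramethylcycloundeca-2,6-dien-4-yl 4-(tert-butyldimethylsilyloxy)benzoate
Conditions: N-ethyl-N'-(3-dimethylaminopropyl)carbodiimide (EDC), 4-(dimethylamino)pyridine, CH2Cl2, 0 °C to rt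
Reagents that add atoms: none
Why: Steglich esterification activates the acid, not the alcohol, so the C4–O bond and its R configuration are retained and no allylic transposition can occur.

Step 11
Reactants: 16 protected diester
Product: 17 target, (1R,2Z,4R,6E)-1-acetoxy-3,7,11,11-tetramethylcycloundeca-2,6-dien-4-yl 4-hydroxybenzoate
Conditions: Bu4NF, AcOH, THF, 0 °C
Reagents that add atoms: none
Why: Aryl silyl ethers are cleaved by buffered fluoride much faster than esters react, so the phenol should be released without touching the acetate or the benzoate.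

**Compound list**
1 | (R)-(−)-carvone | CC1=CC[C@H](CC1=O)C(C)=C | starting material
2 | (−)-cis-carveol, (1R,5R) | CC1=CC[C@H](C[C@H]1O)C(C)=C | intermediate
3 | (1R,5R)-cis-carveol TBS ether | CC1=CC[C@H](C[C@H]1O[Si](C)(C)C(C)(C)C)C(C)=C | intermediate
4 | (4R,6R)-4-(tert-butyldimethylsilyloxy)-3-methyl-6-(prop-1-en-2-yl)cyclohex-2-en-1-one | CC1=CC(=O)[C@H](C[C@H]1O[Si](C)(C)C(C)(C)C)C(C)=C | intermediate
5 | (1R,4R,6R)-4-(tert-butyldimethylsilyloxy)-1-ethenyl-3-methyl-6-(prop-1-en-2-yl)cyclohex-2-en-1-ol | CC1=C[C@](O)(C=C)[C@H](C[C@H]1O[Si](C)(C)C(C)(C)C)C(C)=C | intermediate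
6 | potassium alkoxide of 5 | CC1=C[C@]([O-])(C=C)[C@H](C[C@H]1O[Si](C)(C)C(C)(C)C)C(C)=C.[K+] | intermediate
7 | potassium (1(10)Z,2Z,4R,6E)-4-(tert-butyldimethylsilyloxy)-3,7-dimethylcyclodeca-1(10),2,6-trien-1-olate | C1/C=C([O-])/C=C(C)\[C@H](O[Si](C)(C)C(C)(C)C)C/C=C(C)/C1.[K+] | intermediate
8 | (1(10)Z,2Z,4R,6E)-4-(tert-butyldimethylsilyloxy)-3,7-dimethyl-1-(trimethylsilyloxy)cyclodeca-1(10),2,6-triene (C2 and C9 trans across C1=C10) | C1/C=C(O[Si](C)(C)C)/C=C(C)\[C@H](O[Si](C)(C)C(C)(C)C)C/C=C(C)/C1 | intermediate
9 | (2Z,4R,6E)-4-(tert-butyldimethylsilyloxy)-3,7,11,11-tetramethyl-1-(trimethylsilyloxy)bicyclo[8.1.0]undeca-2,6-diene, trans-fused, one of two converging diastereomers | C1[C@H]2C(C)(C)[C@]2(O[Si](C)(C)C)/C=C(C)\[C@H](O[Si](C)(C)C(C)(C)C)C/C=C(C)/C1 | intermediate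
10 | sodium cyclopropanolate from 9 | C1[C@H]2C(C)(C)[C@]2([O-])/C=C(C)\[C@H](O[Si](C)(C)C(C)(C)C)C/C=C(C)/C1.[Na+] | intermediate
11 | (2Z,4R,6E)-4-(tert-butyldimethylsilyloxy)-3,7,11,11-tetramethylcycloundeca-2,6-dien-1-one | O=C1/C=C(/C)[C@H](O[Si](C)(C)C(C)(C)C)C/C=C(\C)CCCC1(C)C | intermediate
12 | (1R,2Z,4R,6E)-4-(tert-butyldimethylsilyloxy)-3,7,11,11-tetramethylcycloundeca-2,6-dien-1-ol | O[C@@H]1/C=C(/C)[C@H](O[Si](C)(C)C(C)(C)C)C/C=C(\C)CCCC1(C)C | intermediate
13 | (1R,2Z,4R,6E)-4-(tert-butyldimethylsilyloxy)-3,7,11,11-tetramethylcycloundeca-2,6-dien-1-yl acetate | CC(=O)O[C@@H]1/C=C(/C)[C@H](O[Si](C)(C)C(C)(C)C)C/C=C(\C)CCCC1(C)C | intermediate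
14 | (1R,2Z,4R,6E)-4-hydroxy-3,7,11,11-tetramethylcycloundeca-2,6-dien-1-yl acetate | CC(=O)O[C@@H]1/C=C(/C)[C@H](O)C/C=C(\C)CCCC1(C)C | intermediate
15 | 4-(tert-butyldimethylsilyloxy)benzoic acid | OC(=O)c1ccc(O[Si](C)(C)C(C)(C)C)cc1 | starting material
16 | (1R,2Z,4R,6E)-1-acetoxy-3,7,11,11-tetramethylcycloundeca-2,6-dien-4-yl 4-(tert-butyldimethylsilyloxy)benzoate | CC(=O)O[C@@H]1/C=C(/C)[C@H](OC(=O)c2ccc(O[Si](C)(C)C(C)(C)C)cc2)C/C=C(\C)CCCC1(C)C | intermediate
17 | (1R,2Z,4R,6E)-1-acetoxy-3,7,11,11-tetramethylcycloundeca-2,6-dien-4-yl 4-hydroxybenzoate | CC(=O)O[C@@H]1/C=C(/C)[C@H](OC(=O)c2ccc(O)cc2)C/C=C(\C)CCCC1(C)C | target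

Total step count: 11. Longest linear sequence: 11 steps (1 to 17).

**Steps most likely to fail**

**Step 6 (Proposed new method).**
- The risks are three. Transfer of the bulky C(CH3)2 unit to the hindered trisubstituted enol ether may be sluggish or unselective. ZnI2 may isomerise the siloxycyclopropane. The outer C1–C11 bond may open in competition with the zero bridge.
- The fallback uses known chemistry, sets out from 8 and comes back at 11. It inserts CH2 first and adds the methyl groups afterwards.
- Furukawa–Simmons–Smith methylenation (Et2Zn, CH2I2, CH2Cl2) of the enol ether gives the methylene-bridged siloxycyclopropane F1.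
- FeCl3 in DMF at 0 °C opens the zero bridge oxidatively through the more substituted β-keto radical. This again takes the ten-membered ring to the eleven-membered ring and gives the β-chloro ketone F2.
- NaOAc in MeOH eliminates HCl to the cross-conjugated trienone F3.
- [(Ph3P)CuH]6 in benzene reduces only the less hindered disubstituted enone alkene to the dienone F4.
- Two rounds of LiN(iPr)2/MeI at C11, the only enolisable α-carbon, pass through the monomethyl ketone F5 and give 11.

**Step 3.**
- The risks are competing oxidation at the silyloxy-bearing C–H or at the isopropenyl allylic positions, and migration of the isopropenyl alkene into conjugation.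
- The fallback sets out from 3 and comes back at 4. It replaces C–H oxidation by an epoxide-based 1,3-transposition.
- mCPBA epoxidises the more electron-rich ring alkene to the epoxide F6. Both epoxide faces are usable.
- PhSeNa (from PhSeSePh and NaBH4 in EtOH) opens it at the secondary carbon to the hydroxy selenide F7.
- H2O2 oxidation with in situ syn elimination gives the tertiary allylic alcohol F8.
- Pyridinium chlorochromate, (C5H5NH)[CrO3Cl], effects the Babler–Dauben oxidative transposition to 4.

**Step 7.**
- The risk is poor facial selectivity, because both flanks of the ketone are bulky and the ring conformation may oppose the catalyst.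

**Further compounds**
F1 | step 6 | (2Z,4R,6E)-4-(tert-butyldimethylsilyloxy)-3,7-dimethyl-1-(trimethylsilyloxy)bicyclo[8.1.0]undeca-2,6-diene, trans-fused | C1[C@H]2C[C@]2(O[Si](C)(C)C)/C=C(C)\[C@H](O[Si](C)(C)C(C)(C)C)C/C=C(C)/C1
F2 | step 6 | (2Z,4R,6E)-4-(tert-butyldimethylsilyloxy)-10-chloro-3,7-dimethylcycloundeca-2,6-dien-1-one, C10 epimers | O=C1/C=C(/C)[C@H](O[Si](C)(C)C(C)(C)C)C/C=C(\C)CCC(Cl)C1
F3 | step 6 | (2Z,4R,6E,10E)-4-(tert-butyldimethylsilyloxy)-3,7-dimethylcycloundeca-2,6,10-trien-1-one | C1/C=C/C(=O)/C=C(C)\[C@H](O[Si](C)(C)C(C)(C)C)C/C=C(C)/C1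
F4 | step 6 | (2Z,4R,6E)-4-(tert-butyldimethylsilyloxy)-3,7-dimethylcycloundeca-2,6-dien-1-one | O=C1/C=C(/C)[C@H](O[Si](C)(C)C(C)(C)C)C/C=C(\C)CCCC1
F5 | step 6 | (2Z,4R,6E)-4-(tert-butyldimethylsilyloxy)-3,7,11-trimethylcycloundeca-2,6-dien-1-one, C11 epimers | O=C1/C=C(/C)[C@H](O[Si](C)(C)C(C)(C)C)C/C=C(\C)CCCC1C
F6 | step 3 | 2,3-epoxide of 3, both epoxide faces | CC12OC1C[C@H](C[C@H]2O[Si](C)(C)C(C)(C)C)C(C)=C
F7 | step 3 | 2-hydroxy-3-(phenylselanyl) derivative of 3 | CC1(O)C([Se]c2ccccc2)C[C@H](C[C@H]1O[Si](C)(C)C(C)(C)C)C(C)=C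
F8 | step 3 | 6-(tert-butyldimethylsilyloxy)-1-methyl-4-(prop-1-en-2-yl)cyclohex-2-en-1-ol | CC1(O)C=C[C@H](C[C@H]1O[Si](C)(C)C(C)(C)C)C(C)=C
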